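## Retrosynthetic overview

1. Numbering: cyclopentane C1 (fusion CH)–C2–C3 (CHOH)–C4 (CMe2)–C5 (fusion C–OH); cycloheptanone C5–C6–C7–C8 (CHMe)–C9 (Me, C11–C12–butenolide)–C10 (C=O)–C1. The plan rests on C6–C7, the only bond of the seven-membered ring that joins two bare CH2 groups; it lies between the crowded carbinol C5 and the C8/C9 stereodiad.
2. Last: the butenolide is attached at C12 by B-alkyl Suzuki coupling. The C10 ketone is unmasked from a silyl ether only after all basic steps, because the C5–OH/C10=O ketol is base-labile.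
3. Key: C6=C7 arises by Ramberg–Bäcklund loss of SO2 from the thiocane 1,1-dioxide C5–C6–S–C7–C8–C9–C10–C1 (8 → 7 ring contraction) and is then hydrogenated.
4. Thiocane: a C7 thiolate opens a C5 spiro-epoxide at C6 and reveals O5. C6 comes from chloromethyllithium added to the C5 ketone anti to the C1 side chain.
5. C1–C10: selenolate-relayed Michael–aldol of a 4-silyloxy-5,5-dimethylcyclopentenone (from 2,2-dimethylcyclopentane-1,3-dione, CBS) with an α-quaternary aldehyde (from (S)-β-methyl-γ-butyrolactone, two anti alkylations). Ring order: cyclopentane (bought) → thiocane → cycloheptene → butenolide (bought, attached last).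

Key step: step 18

Convention: α is the cyclopentane face that carries O3 (in the target also O5 and C10); β is the face that carries C6 and H1.
Assumption: (S)-4-methyldihydrofuran-2(3H)-one is taken as a catalogue compound (otherwise one step by Ru–BINAP hydrogenation of 4-methylfuran-2(5H)-one).
Assumption: the C10 carbinol is drawn with the anti-aldol configuration expected from a closed transition state; it is a spectator centre erased in step 23, so its epimer would serve equally.

## Route

Step 1
Reactants: 1 2,2-dimethylcyclopentane-1,3-dione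
Product: 2 (R)-3-hydroxy-2,2-dimethylcyclopentan-1-one
Conditions: (S)-Me-CBS (20 mol %), BH3·SMe2 (0.6 equiv), THF, −40 °C; MeOH
Reagents that add atoms: none
Why: Corey–Bakshi–Shibata reduction desymmetrises the dione; with quaternary C4 as the large and CH2 as the small flank, the (S)-catalyst should deliver hydride in the sense it shows with acetophenone and set C3 as R, while substoichiometric borane limits diol formation.

Step 2
Reactants: 2 (R)-3-hydroxy-2,2-dimethylcyclopentan-1-one
Product: 3 (R)-3-(tert-butyldimethylsilyloxy)-2,2-dimethylcyclopentan-1-one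
Conditions: TBSOTf, 2,6-lutidine, CH2Cl2, 0 °C
Reagents that add atoms: tert-butyldimethylsilyl triflate, CC(C)(C)[Si](C)(C)OS(=O)(=O)C(F)(F)F
Why: Silyl triflate with a hindered pyridine base silylates the neopentyl carbinol without generating the alkoxide that would open this β-hydroxy ketone by retro-aldol cleavage.

Step 3
Reactants: 3 (R)-3-(tert-butyldimethylsilyloxy)-2,2-dimethylcyclopentan-1-one
Product: 6 (R)-4-(tert-butyldimethylsilyloxy)-5,5-dimethylcyclopent-2-en-1-one, via lithium enolate 4 (not isolated), via trimethylsilyl enol ether 5 (not isolated)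
Conditions: LDA, THF, −78 °C; TMSCl; then Pd(OAc)2 (1.05 equiv), MeCN, rt
Reagents that add atoms: none
Why: Saegusa–Ito dehydrogenation works here because only C1 can be enolised (C4 is quaternary), and Pd(II) oxidation of the enol silane places the C1=C2 double bond next to the untouched C3 stereocentre.

Step 4
Reactants: 7 (S)-4-methyldihydrofuran-2(3H)-one
Product: 9 (3S,4S)-3,4-dimethyldihydrofuran-2(3H)-one (trans), via lithium enolate 8 (not isolated)
Conditions: LDA, THF, −78 °C; MeI
Reagents that add atoms: iodomethane, CI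
Why: In this kinetic lactone enolate alkylation methyl iodide should enter anti to the C8 methyl group, and the new C9 centre is planarised again in step 5 so its ratio is of no consequence.

Step 5
Reactants: 9 (3S,4S)-3,4-dimethyldihydrofuran-2(3H)-one; 10 benzyl 2-iodoethyl ether
Product: 12 (3S,4S)-3-[2-(benzyloxy)ethyl]-3,4-dimethyldihydrofuran-2(3H)-one (methyl groups cis), via lithium enolate 11 (not isolated)
Conditions: LDA, THF, −78 °C; DMPU; 10, −78 → −20 °C
Reagents that add atoms: none
Why: The tetrasubstituted enolate of a β-substituted γ-butyrolactone is alkylated on the face opposite to the adjacent C8 methyl group, so bringing in the chain last should put C11 trans and the C9 methyl cis to the C8 methyl, as the target requires.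

Step 6
Reactants: 12 (3S,4S)-3-[2-(benzyloxy)ethyl]-3,4-dimethyldihydrofuran-2(3H)-one
Product: 13 (3S,4S)-3-[2-(benzyloxy)ethyl]-3,4-dimethyltetrahydrofuran-2-ol (lactol, anomers)
Conditions: DIBAL-H (1.1 equiv), CH2Cl2, −78 °C; Rochelle salt
Reagents that add atoms: none
Why: At −78 °C DIBAL-H reduction stops at the tetrahedral aluminium lactolate, which gives the lactol on work-up; the anomeric centre is lost in the next step.

Step 7
Reactants: 13 (3S,4S)-3-[2-(benzyloxy)ethyl]-3,4-dimethyltetrahydrofuran-2-ol
Product: 14 (2S,3R)-3-[2-(benzyloxy)ethyl]-2,3-dimethylpent-4-en-1-ol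
Conditions: Ph3PCH3Br, KOt-Bu, THF, 0 °C → reflux
Reagents that add atoms: methyltriphenylphosphonium bromide, C[P+](c1ccccc1)(c1ccccc1)c1ccccc1.[Br-]
Why: Wittig methylenation traps the open hydroxy-aldehyde form of the lactol, frees O7 and masks C10 as a vinyl group, which tells apart two primary positions that would be almost equally hindered in the corresponding diol.

Step 8
Reactants: 14 (2S,3R)-3-[2-(benzyloxy)ethyl]-2,3-dimethylpent-4-en-1-ol
Product: 15 benzyl (3R,4S)-5-chloro-3-ethenyl-3,4-dimethylpentyl ether
Conditions: PPh3, CCl4, MeCN, rt → 50 °C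
Reagents that add atoms: carbon tetrachloride, ClC(Cl)(Cl)Cl
Why: Appel chlorination converts the only hydroxyl group by SN2 at C7 without touching a stereocentre, and a chloride is chosen because it should survive the selenolate, lithium aldolate, tin hydride and carbenoid of the later steps.

Step 9
Reactants: 15 benzyl (3R,4S)-5-chloro-3-ethenyl-3,4-dimethylpentyl ether
Product: 16 (2S,3S)-2-[2-(benzyloxy)ethyl]-4-chloro-2,3-dimethylbutanal
Conditions: OsO4 (2 mol %), NaIO4, 2,6-lutidine, dioxane–H2O, rt
Reagents that add atoms: sodium periodate, [Na+].[O-]I(=O)(=O)=O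
Why: Lutidine-buffered Lemieux–Johnson cleavage of the monosubstituted alkene gives the non-enolisable α-quaternary aldehyde and leaves the benzyl ether and the chloride alone.

Step 10
Reactants: 6 (R)-4-(tert-butyldimethylsilyloxy)-5,5-dimethylcyclopent-2-en-1-one; 16 (2S,3S)-2-[2-(benzyloxy)ethyl]-4-chloro-2,3-dimethylbutanal
Product: 18 seleno aldol (C5 ketone; 3α-OTBS; 2β-SePh; at C1α the chain C10H(OH)–C9(Me)(CH2CH2OBn)–C8H(Me)–C7H2Cl), via β-seleno lithium enolate 17 (not isolated)
Conditions: PhSeH, n-BuLi, THF, −78 °C; 6; then 16, −78 °C; AcOH, −78 °C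
Reagents that add atoms: benzeneselenol, [SeH]c1ccccc1
Why: In this chalcogenide-mediated tandem Michael–aldol the soft, non-basic selenolate adds to C2 anti to the vicinal C3 silyloxy group and the enolate then takes up the aldehyde at C1 anti to the vicinal C2 selenide, so C10 should end cis to O3 (the trans,trans relay of three-component cyclopentenone couplings, which a direct aldol of 3 with its remote 1,3-bias cannot guarantee), while the closed transition state of the ring (E)-enolate favours the anti carbinol at C10.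

Step 11
Reactants: 18 seleno aldol
Product: 19 10-O-triethylsilyl ether of 18
Conditions: TESOTf, 2,6-lutidine, CH2Cl2, −78 → 0 °C
Reagents that add atoms: triethylsilyl triflate, CC[Si](CC)(CC)OS(=O)(=O)C(F)(F)F
Why: Silyl triflate and lutidine cap the hindered aldol hydroxyl in a medium too weakly basic for retro-aldol or retro-Michael loss of selenolate, and TES is chosen so that O10 can later be freed beside the C3 TBS ether.

Step 12
Reactants: 19 10-O-triethylsilyl ether of 18
Product: 20 ketone (as 19 but C2H2; C1 side chain α, 3α-OTBS)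
Conditions: n-Bu3SnH, Et3B (cat.), air, toluene, 0 °C → rt
Reagents that add atoms: none
Why: In this radical deselenation stannyl radicals abstract the phenylselanyl group orders of magnitude faster than a primary chloride, the C2 radical has no fragmentation pathway, and C1 is not involved so its configuration is kept.

Step 13
Reactants: 20 ketone
Product: 21 chlorohydrin (5α-OH, 5β-CH2Cl = C6; otherwise as 20)
Conditions: ClCH2I, MeLi·LiBr, THF–Et2O, −78 °C (Barbier mode); AcOH, −78 °C
Reagents that add atoms: chloroiodomethane, ClCI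
Why: In this halomethyllithium addition the small, weakly basic carbenoid, made by I/Li exchange in the presence of the ketone, should attack the hindered C5 carbonyl from the β face, opposite to both the C1 side chain and the C3 silyloxy group, which sets C6 trans to C10 and O5 cis to O3, and the cold acidic quench keeps the adduct as the chlorohydrin.

Step 14
Reactants: 21 chlorohydrin
Product: 22 C7 thioacetate (C7–SAc; C5 chlorohydrin retained)
Conditions: KSAc, NaI (cat.), DMF, 60 °C
Reagents that add atoms: potassium thioacetate, CC(=O)[S-].[K+]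
Why: Iodide-catalysed SN2 with thioacetate should take place only at C7, because the C6 chloride is neopentyl and the weakly basic medium does not close the chlorohydrin.

Step 15
Reactants: 22 C7 thioacetate
Product: 24 trans-fused thiocane (S between C6 and C7; free 5α-OH; 3α-OTBS; 10-OTES; C12-OBn), via spiro-epoxy thiolate 23 (not isolated)
Conditions: K2CO3, degassed MeOH–THF, slow addition to 0.002 M, rt
Reagents that add atoms: none
Why: Methanolysis frees the thiolate, carbonate closes the chlorohydrin to the C5 spiro-epoxide without touching the C5–O bond, and the soft thiolate opens it by SN2 at the methylene C6 (distal carbon, formally 8-endo) under high dilution, so O5 keeps the configuration set in step 13.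

Step 16
Reactants: 24 trans-fused thiocane
Product: 25 5-O-triethylsilyl ether of 24
Conditions: TESOTf, 2,6-lutidine, CH2Cl2, 0 °C → rt
Reagents that add atoms: triethylsilyl triflate, CC[Si](CC)(CC)OS(=O)(=O)C(F)(F)F
Why: A silyl triflate is among the few electrophiles that reach this tertiary carbinol; O5 must be capped because the free β-alkoxide of the coming sulfone would fragment by retro-addition, and a bridging O3/O5 acetonide is avoided because its endo methyl group would be pressed against C10 under the ring.

Step 17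
Reactants: 25 5-O-triethylsilyl ether of 24
Product: 26 thiocane 1,1-dioxide (Ramberg–Bäcklund precursor; 3α-OTBS, 5α-OTES, 10-OTES, C12-OBn)
Conditions: m-CPBA (2.5 equiv), NaHCO3, CH2Cl2, 0 °C
Reagents that add atoms: 3-chloroperbenzoic acid, O=C(OO)c1cccc(Cl)c1
Why: Buffered peracid oxidation takes the sulfide to the sulfone, and the substrate holds no alkene or other oxidisable group.

Step 18
Reactants: 26 thiocane 1,1-dioxide
Product: 29 trans-fused hydroazulene with a C6=C7 double bond (3α-OTBS; 5α-OTES; 10-OTES; C12-OBn), via α-bromo sulfone 27 (not isolated), via episulfone 28 (not isolated)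
Conditions: KOH/Al2O3, CBr2F2, t-BuOH–CH2Cl2, 0 °C → rt
Reagents that add atoms: none
Why: Hydroxide deprotonates one of the two sulfone α-methylenes (C6 or C7), the carbanion is brominated by halophilic attack on CBr2F2, a second deprotonation on the other side of sulfur displaces bromide to give episulfone 28, and this loses SO2 cheletropically (Meyers–Chan form of the Ramberg–Bäcklund reaction). The closest known cases are the contractions of thiepane and thiocane 1,1-dioxides, β-alkoxy-substituted ones included, to cyclohexenes and cycloheptenes. The C6–C7 bond forms in a 3-exo-tet closure across sulfur that at the same time closes the seven-membered carbocycle, and the site of bromination does not matter because both α-bromo sulfones lead to the same alkene. No stereocentre is created, none of those present sits on an acidic carbon, and the ring size enforces a cis double bond. The step needs deprotonation only at C6 and C7, which is secured because the substrate carries nothing but ethers, C10 being masked as a silyl ether. It also needs the 1,3-elimination to outrun E1cB loss of the C5 silyloxy group from the C6 carbanion, which the fast bromine transfer, the good bromide leaving group and the modest leaving ability of a silanolate should favour.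

Step 19
Reactants: 29 trans-fused hydroazulene with a C6=C7 double bond
Product: 31 primary alcohol (C6–C7 saturated; C12–OH; silyl ethers retained), via saturated benzyl ether 30 (not isolated)
Conditions: H2 (1 atm), PtO2, EtOAc, rt; then Pd(OH)2/C, H2, same flask, rt
Reagents that add atoms: none
Why: Adams catalyst saturates the cis double bond with little tendency to shift it towards C8 (which would endanger that stereocentre) or to cleave the allylic C5–O bond, and Pearlman's catalyst added afterwards hydrogenolyses the benzyl ether, no stereocentre being formed.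

Step 20
Reactants: 31 primary alcohol
Product: 32 primary iodide (C12–I)
Conditions: I2, PPh3, imidazole, CH2Cl2, 0 °C
Reagents that add atoms: iodine, II
Why: Garegg–Samuelsson iodination converts the only free hydroxyl group, and because O10 is still silylated no tetrahydrofuran can form by attack of O10 on C12.

Step 21
Reactants: 32 primary iodide; 33 4-bromofuran-2(5H)-one
Product: 36 butenolide tris(silyl ether) (C12 bound to C4 of the furanone), via alkyllithium 34 (not isolated), via lithium borinate 35 (not isolated)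
Conditions: t-BuLi (2.1 equiv), Et2O, −78 °C; B-MeO-9-BBN, THF, −78 °C → rt; then 33, PdCl2(dppf) (5 mol %), AsPh3, K3PO4 (aq), DMF, rt
Reagents that add atoms: none
Why: This is a B-alkyl Suzuki–Miyaura coupling by the lithiation–borinate protocol, in which I/Li exchange, capture by B-methoxy-9-BBN and Pd-catalysed transfer of the primary alkyl group to the β-bromo butenolide should proceed cleanly because the substrate has neither a carbonyl group nor an acidic proton at this stage.

Step 22
Reactants: 36 butenolide tris(silyl ether)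
Product: 37 C10 alcohol (10-OH; 5α-OTES and 3α-OTBS retained)
Conditions: HF·pyridine, pyridine, THF, 0 °C
Reagents that add atoms: none
Why: Buffered HF·pyridine discriminates between triethylsilyl and tert-butyldimethylsilyl ethers and should take the secondary C10 TES ether first, while any material that also loses the tertiary C5 TES ether converges in step 24.

Step 23
Reactants: 37 C10 alcohol
Product: 38 C10 ketone (5α-OTES, 3α-OTBS)
Conditions: Dess–Martin periodinane, NaHCO3, CH2Cl2, rt
Reagents that add atoms: none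
Why: Dess–Martin oxidation handles hindered secondary alcohols under near-neutral conditions, erases the spectator centre C10 and avoids enolisation at C1 or β-elimination of O5.

Step 24
Reactants: 38 C10 ketone
Product: 39 target, 4-{2-[(2R,3aS,5S,6R,8aS)-2,8a-dihydroxy-1,1,5,6-tetramethyl-4-oxodecahydroazulen-5-yl]ethyl}furan-2(5H)-one
Conditions: HF (48 % aq), MeCN, 0 °C → rt
Reagents that add atoms: none
Why: Aqueous HF in acetonitrile removes both remaining silyl ethers in a mildly acidic, base-free medium that the ketol (prone to retro-aldol and C1 epimerisation under base) and the butenolide should tolerate.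

## Compound list

1 | 2,2-dimethylcyclopentane-1,3-dione | CC1(C)C(=O)CCC1=O | starting material
2 | (R)-3-hydroxy-2,2-dimethylcyclopentan-1-one | O=C1CC[C@@H](O)C1(C)C | intermediate
3 | (R)-3-(tert-butyldimethylsilyloxy)-2,2-dimethylcyclopentan-1-one | O=C1CC[C@@H](O[Si](C)(C)C(C)(C)C)C1(C)C | intermediate
4 | lithium enolate of 3 | [Li]OC1=CC[C@@H](O[Si](C)(C)C(C)(C)C)C1(C)C | intermediate
5 | trimethylsilyl enol ether of 3 | C[Si](C)(C)OC1=CC[C@@H](O[Si](C)(C)C(C)(C)C)C1(C)C | intermediate
6 | (R)-4-(tert-butyldimethylsilyloxy)-5,5-dimethylcyclopent-2-en-1-one | O=C1C=C[C@@H](O[Si](C)(C)C(C)(C)C)C1(C)C | intermediate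
7 | (S)-4-methyldihydrofuran-2(3H)-one | C[C@@H]1COC(=O)C1 | starting material
8 | lithium enolate of 7 | C[C@@H]1COC(O[Li])=C1 | intermediate
9 | (3S,4S)-3,4-dimethyldihydrofuran-2(3H)-one | C[C@@H]1COC(=O)[C@H]1C | intermediate
10 | benzyl 2-iodoethyl ether | ICCOCc1ccccc1 | starting material
11 | lithium enolate of 9 | C[C@@H]1COC(O[Li])=C1C | intermediate
12 | (3S,4S)-3-[2-(benzyloxy)ethyl]-3,4-dimethyldihydrofuran-2(3H)-one | C[C@@H]1COC(=O)[C@@]1(C)CCOCc1ccccc1 | intermediate
13 | (3S,4S)-3-[2-(benzyloxy)ethyl]-3,4-dimethyltetrahydrofuran-2-ol (anomers) | C[C@@H]1COC(O)[C@@]1(C)CCOCc1ccccc1 | intermediate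
14 | (2S,3R)-3-[2-(benzyloxy)ethyl]-2,3-dimethylpent-4-en-1-ol | C[C@H](CO)[C@](C)(CCOCc1ccccc1)C=C | intermediate
15 | benzyl (3R,4S)-5-chloro-3-ethenyl-3,4-dimethylpentyl ether | C[C@H](CCl)[C@](C)(CCOCc1ccccc1)C=C | intermediate
16 | (2S,3S)-2-[2-(benzyloxy)ethyl]-4-chloro-2,3-dimethylbutanal | C[C@H](CCl)[C@](C)(CCOCc1ccccc1)C=O | intermediate
17 | β-seleno lithium enolate (2β-SePh, 3α-OTBS) | [Li]OC1=C[C@H]([Se]c2ccccc2)[C@@H](O[Si](C)(C)C(C)(C)C)C1(C)C | intermediate
18 | seleno aldol (2β-SePh, 3α-OTBS, C1α side chain, 10-OH) | C[C@H](CCl)[C@](C)(CCOCc1ccccc1)[C@@H](O)[C@H]1[C@H]([Se]c2ccccc2)[C@@H](O[Si](C)(C)C(C)(C)C)C(C)(C)C1=O | intermediate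
19 | 10-O-TES ether of 18 | C[C@H](CCl)[C@](C)(CCOCc1ccccc1)[C@@H](O[Si](CC)(CC)CC)[C@H]1[C@H]([Se]c2ccccc2)[C@@H](O[Si](C)(C)C(C)(C)C)C(C)(C)C1=O | intermediate
20 | deselenated C5 ketone | C[C@H](CCl)[C@](C)(CCOCc1ccccc1)[C@@H](O[Si](CC)(CC)CC)[C@H]1C[C@@H](O[Si](C)(C)C(C)(C)C)C(C)(C)C1=O | intermediate
21 | chlorohydrin (5α-OH, 5β-CH2Cl) | C[C@H](CCl)[C@](C)(CCOCc1ccccc1)[C@@H](O[Si](CC)(CC)CC)[C@H]1C[C@@H](O[Si](C)(C)C(C)(C)C)C(C)(C)[C@]1(O)CCl | intermediate
22 | C7 thioacetate of 21 | C[C@H](CSC(C)=O)[C@](C)(CCOCc1ccccc1)[C@@H](O[Si](CC)(CC)CC)[C@H]1C[C@@H](O[Si](C)(C)C(C)(C)C)C(C)(C)[C@]1(O)CCl | intermediate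
23 | spiro-epoxy thiolate (potassium salt) | C[C@H](C[S-])[C@](C)(CCOCc1ccccc1)[C@@H](O[Si](CC)(CC)CC)[C@H]1C[C@@H](O[Si](C)(C)C(C)(C)C)C(C)(C)[C@]12CO2.[K+] | intermediate
24 | trans-fused thiocane, free 5α-OH | C[C@@H]1CSC[C@]2(O)[C@H](C[C@@H](O[Si](C)(C)C(C)(C)C)C2(C)C)[C@H](O[Si](CC)(CC)CC)[C@@]1(C)CCOCc1ccccc1 | intermediate
25 | 5-O-TES thiocane | C[C@@H]1CSC[C@]2(O[Si](CC)(CC)CC)[C@H](C[C@@H](O[Si](C)(C)C(C)(C)C)C2(C)C)[C@H](O[Si](CC)(CC)CC)[C@@]1(C)CCOCc1ccccc1 | intermediate
26 | thiocane 1,1-dioxide (key-step precursor) | C[C@@H]1CS(=O)(=O)C[C@]2(O[Si](CC)(CC)CC)[C@H](C[C@@H](O[Si](C)(C)C(C)(C)C)C2(C)C)[C@H](O[Si](CC)(CC)CC)[C@@]1(C)CCOCc1ccccc1 | intermediate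
27 | α-bromo sulfone (Br drawn at C7, configuration there undefined) | C[C@@H]1C(Br)S(=O)(=O)C[C@]2(O[Si](CC)(CC)CC)[C@H](C[C@@H](O[Si](C)(C)C(C)(C)C)C2(C)C)[C@H](O[Si](CC)(CC)CC)[C@@]1(C)CCOCc1ccccc1 | intermediate
28 | episulfone across C6–C7 (cis-fused, face undefined) | C[C@@H]1C2S(=O)(=O)C2[C@]3(O[Si](CC)(CC)CC)[C@H](C[C@@H](O[Si](C)(C)C(C)(C)C)C3(C)C)[C@H](O[Si](CC)(CC)CC)[C@@]1(C)CCOCc1ccccc1 | intermediate
29 | trans-fused hydroazulene with C6=C7 (key-step product) | C[C@@H]1C=C[C@]2(O[Si](CC)(CC)CC)[C@H](C[C@@H](O[Si](C)(C)C(C)(C)C)C2(C)C)[C@H](O[Si](CC)(CC)CC)[C@@]1(C)CCOCc1ccccc1 | intermediate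
30 | saturated benzyl ether | C[C@@H]1CC[C@]2(O[Si](CC)(CC)CC)[C@H](C[C@@H](O[Si](C)(C)C(C)(C)C)C2(C)C)[C@H](O[Si](CC)(CC)CC)[C@@]1(C)CCOCc1ccccc1 | intermediate
31 | primary alcohol (C12–OH) | C[C@@H]1CC[C@]2(O[Si](CC)(CC)CC)[C@H](C[C@@H](O[Si](C)(C)C(C)(C)C)C2(C)C)[C@H](O[Si](CC)(CC)CC)[C@@]1(C)CCO | intermediate
32 | primary iodide (C12–I) | C[C@@H]1CC[C@]2(O[Si](CC)(CC)CC)[C@H](C[C@@H](O[Si](C)(C)C(C)(C)C)C2(C)C)[C@H](O[Si](CC)(CC)CC)[C@@]1(C)CCI | intermediate
33 | 4-bromofuran-2(5H)-one | O=C1C=C(Br)CO1 | starting material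
34 | C12 alkyllithium | C[C@@H]1CC[C@]2(O[Si](CC)(CC)CC)[C@H](C[C@@H](O[Si](C)(C)C(C)(C)C)C2(C)C)[C@H](O[Si](CC)(CC)CC)[C@@]1(C)CC[Li] | intermediate
35 | lithium B-alkyl-B-methoxy-9-BBN borinate | C[C@@H]1CC[C@]2(O[Si](CC)(CC)CC)[C@H](C[C@@H](O[Si](C)(C)C(C)(C)C)C2(C)C)[C@H](O[Si](CC)(CC)CC)[C@@]1(C)CC[B-]1(OC)C2CCCC1CCC2.[Li+] | intermediate
36 | butenolide tris(silyl ether) | C[C@@H]1CC[C@]2(O[Si](CC)(CC)CC)[C@H](C[C@@H](O[Si](C)(C)C(C)(C)C)C2(C)C)[C@H](O[Si](CC)(CC)CC)[C@@]1(C)CCC1=CC(=O)OC1 | intermediate
37 | C10 alcohol | C[C@@H]1CC[C@]2(O[Si](CC)(CC)CC)[C@H](C[C@@H](O[Si](C)(C)C(C)(C)C)C2(C)C)[C@H](O)[C@@]1(C)CCC1=CC(=O)OC1 | intermediate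
38 | C10 ketone | C[C@@H]1CC[C@]2(O[Si](CC)(CC)CC)[C@H](C[C@@H](O[Si](C)(C)C(C)(C)C)C2(C)C)C(=O)[C@@]1(C)CCC1=CC(=O)OC1 | intermediate
39 | CNP0077405.1 (1S,3R,5S,8R,9S in the numbering used here) | C[C@@H]1CC[C@]2(O)[C@H](C[C@@H](O)C2(C)C)C(=O)[C@@]1(C)CCC1=CC(=O)OC1 | target

## Step count and risks

Total step count: 24. Longest linear sequence: 21 (steps 4–9, then 10–24, from 7).

**Step 18.** Three things may go wrong.
- The C6 carbanion may expel the C5 silyloxy group (E1cB).
- Hydroxide may strip a triethylsilyl ether, after which the freed β-alkoxide fragments by retro-addition.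
- Over-bromination may set in.

The fallback separates halogenation from the base step. It sets out from sulfide 25. N-Chlorosuccinimide in CH2Cl2 at 0 °C gives the α-chloro sulfide F1 by Pummerer-type chlorination. m-CPBA at −20 °C oxidises it without delay to the α-chloro sulfone F2. Treating this preformed halo sulfone with KOt-Bu in THF at −78 → 0 °C (classical Ramberg–Bäcklund reaction) needs only one deprotonation, in a hydroxide-free medium at low temperature. The fallback rejoins the route at 29.

**Step 10.** The selenolate addition may reverse (retro-Michael) faster than the neopentyl aldehyde is captured, and the stereochemical relay may erode.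

The fallback makes the C1–C10 bond without regard to C1 and sets C1 afterwards by hydrogen delivery.
- It sets out from 3 and 16; the LDA enolate of 3 adds to 16 to give the aldol F3 as a mixture at C1 and C10.
- TESOTf/2,6-lutidine gives the silyl ether F4.
- Soft enolisation with TMSOTf/Et3N gives the trimethylsilyl enol ether F5.
- Pd(OAc)2 (Saegusa–Ito) gives the 2-substituted cyclopentenone F6, at which stage the C10 epimers are separated.
- Hydrogenation (H2, Pd/C, EtOAc, trace pyridine to spare the benzyl ether) adds hydrogen to C1=C2 on the face anti to the allylic C3 silyloxy group.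

This places H1 β, and the fallback rejoins the route at 20.

**Step 15.** Intermolecular epoxide opening (oligomerisation) or disulfide formation may outpace the eight-membered closure.

The fallback forms the two C–S bonds in the opposite order. It sets out from 21. Excess NaSH with K2CO3 in degassed MeOH–DMF at rt closes the chlorohydrin and opens the epoxide intermolecularly at C6, while the C7 chloride stays inert at this temperature; this gives the hydroxy thiol F7. Cs2CO3 and Bu4NI in DMF at 60 °C under high dilution then close the S–C7 bond in an unconstrained 8-exo-tet displacement. The fallback rejoins the route at 24.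

Further compounds
F1 | step 18 | α-chloro sulfide (Cl drawn at C7) | C[C@@H]1C(Cl)SC[C@]2(O[Si](CC)(CC)CC)[C@H](C[C@@H](O[Si](C)(C)C(C)(C)C)C2(C)C)[C@H](O[Si](CC)(CC)CC)[C@@]1(C)CCOCc1ccccc1
F2 | step 18 | α-chloro sulfone (Cl drawn at C7) | C[C@@H]1C(Cl)S(=O)(=O)C[C@]2(O[Si](CC)(CC)CC)[C@H](C[C@@H](O[Si](C)(C)C(C)(C)C)C2(C)C)[C@H](O[Si](CC)(CC)CC)[C@@]1(C)CCOCc1ccccc1
F3 | step 10 | aldol of 3 and 16 (mixture at C1 and C10) | C[C@H](CCl)[C@](C)(CCOCc1ccccc1)C(O)C1C[C@@H](O[Si](C)(C)C(C)(C)C)C(C)(C)C1=O
F4 | step 10 | 10-O-TES ether of F3 | C[C@H](CCl)[C@](C)(CCOCc1ccccc1)C(O[Si](CC)(CC)CC)C1C[C@@H](O[Si](C)(C)C(C)(C)C)C(C)(C)C1=O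
F5 | step 10 | trimethylsilyl enol ether of F4 | C[C@H](CCl)[C@](C)(CCOCc1ccccc1)C(O[Si](CC)(CC)CC)C1=C(O[Si](C)(C)C)C(C)(C)[C@H](O[Si](C)(C)C(C)(C)C)C1
F6 | step 10 | 2-substituted cyclopentenone (C1=C2; C10 as in 20) | C[C@H](CCl)[C@](C)(CCOCc1ccccc1)[C@@H](O[Si](CC)(CC)CC)C1=C[C@@H](O[Si](C)(C)C(C)(C)C)C(C)(C)C1=O
F7 | step 15 | hydroxy thiol (5α-OH, C6–SH, C7–Cl) | C[C@H](CCl)[C@](C)(CCOCc1ccccc1)[C@@H](O[Si](CC)(CC)CC)[C@H]1C[C@@H](O[Si](C)(C)C(C)(C)C)C(C)(C)[C@]1(O)CS
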